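The numbers in the tables are calculated from invented constants; noise was put on by code.

Watch how fast product climbs for each unit of free enzyme, and hold that against the level at which product stops.

in all of them: substrate 0.16 M; added ligand 4.6 µM

| charge | free enzyme | temperature | remark | time |
|---|---|---|---|---|
| Monday's | 1.4 µM | −35 °C | run made earlier |  |
| Thursday's | 5.8 µM | 0 °C | run made earlier |  |
| west | 2.9 µM | 30 °C |  | 50 min |
| north-west | 2.9 µM | 10 °C |  | 50 min |
| south-west | 2.9 µM | −10 °C |  | 50 min |
| north-east | 2.9 µM | −30 °C |  | 50 min |

| run | time / min | product / % |
|---|---|---|
| Monday's | 60.0 | 3.4 |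
| Monday's | 180 | 7.8 |
| Monday's | 360 | 14.4 |
| Monday's | 480 | 19.6 |
| Monday's | 720 | 25.7 |
| Monday's | 900 | 31.3 |
| Monday's | 1200 | 37.2 |
| Thursday's | 20.0 | 41.3 |
| Thursday's | 25.0 | 41.1 |
| Thursday's | 40.0 | 41.4 |
| Thursday's | 60.0 | 41.9 |
| Thursday's | 80.0 | 41.6 |
| Thursday's | 120 | 42.7 |
| Thursday's | 240 | 41.3 |

(standard deviation of a reading: 0.5 percentage points)

1. which flask leads in amount of product, in percent of the substrate charged ("all alike" within 1.5 percentage points) (west / north-west / south-west / north-east / all alike)
2. how much product is there at the end, in percent of the substrate charged: west
3. how much product is there at the end, in percent of the substrate charged: north-west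
4. how much product is there at the end, in percent of the substrate charged: south-west
5. how much product is there at the end, in percent of the substrate charged: north-east

- what may be going on: free enzyme -> unfolded enzyme; substrate + free enzyme <-> starting complex; starting complex <-> free enzyme + product; free enzyme + added ligand <-> idle complex

Two extreme flasks can be reckoned in the head (kinetic against thermodynamic control). In the first, the flask is at rest: product and substrate stand in a fixed ratio, and the even split, ratio one, is the zero of the scale. Thursday's run, flat between 41.1% and 42.7% from 20.0 min on, reads as such a rest at 0 °C, with a ratio of 0.721, somewhat below the even split.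

In the second, nothing runs back and product grows in a straight line with free enzyme and time. Monday's run gives the slope: 7.8% at 180 min with 1.4 µM makes w = 3.10 × 10⁻⁴ /min/µM, the yield per enzyme, meaning the share of the charged substrate turned into product per minute and per µM of free enzyme. It is a reading and carries the scatter of one.

With 2.9 µM for 50 min, the line at this w, read at Monday's −35 °C, reaches 4.49% for north-east's charge. That is far less than the 37.2% that Monday's run read at 1200 min, up from 31.3% at 900 min, so in north-east running back should count for little and the flask should stay near a straight line. But north-east stands at −30 °C against Monday's −35 °C, so this reckoning puts it above the line, by a warming factor that these runs do not give exactly. West at 30 °C and north-west at 10 °C should lie near their rest levels, since Thursday's run, at 0 °C with 5.8 µM of free enzyme, was flat by 20.0 min, a time shorter than their 50 min.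

The forecast named north-west as leader, with 30% for west, 36.5% for north-west, 35% for south-west and 8.5% for north-east, and added: “North-west narrowly leads, and this call is uncertain”.

The flasks give 23.2% in west, 34.6% in north-west, 38.7% in south-west and 8.51% in north-east, so south-west leads.

    free enzyme → unfolded enzyme (k = 0.00540 /min, Ea = 194 kJ/mol)
    substrate + free enzyme ⇌ starting complex (K = 3.40 /M, k = 1.30 × 10⁵ /M/s, Ea = 10.0 kJ/mol, ΔH = −6.00 kJ/mol)
    starting complex ⇌ free enzyme + product (K = 0.0890 M, k = 65000 /min, Ea = 59.0 kJ/mol, ΔH = −14.0 kJ/mol)
    free enzyme + added ligand ⇌ idle complex (K = 1.50 × 10⁵ /M, k = 30000 /M/min, Ea = 48.0 kJ/mol, ΔH = −34.0 kJ/mol)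
    (constants at 30 °C)

Left until 500 min, south-west reaches 50.3% and north-east 50.1%, so neither has come to rest at 50 min, while product in west stays at 23.2% and in north-west at 34.6%. North-east's 8.51% stands at 1.90 times its line. For a neighbour of north-east charged with 0.720 µM of free enzyme, w and that factor reckon 2.11%; the computed result is 2.18%.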